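## Structural features

The target is a B-type proanthocyanidin dimer built from two flavan-3-ol units. The upper unit is a 7,4'-dihydroxyflavan-3-ol (5-deoxy resorcinol-type ring A, p-hydroxyphenyl ring B, pyran ring C); the lower unit is (−)-epicatechin (phloroglucinol-type ring D, catechol ring E, pyran ring F). The units are joined by one C–C bond from C4 of ring C to C8 of ring D, the ring D carbon between the pyran oxygen and the 7-hydroxyl. Ring C carries three contiguous stereocentres, C2 (R), C3 (R) and C4 (S); the ring B aryl group at C2, the hydroxyl at C3 and the ring D aryl group at C4 all lie on one face (2,3-cis-3,4-cis, a 4α linkage of an epi-type unit). Ring F carries the two adjacent stereocentres of epicatechin (2R,3R, cis). Six phenols including a catechol make the free compound sensitive to oxidation, the electron-rich ring D makes the C4–C8 bond acid-labile through ipso protonation, and C2 of a free phenolic flavan epimerises in base. The real difficulty is the all-cis array on ring C: a nucleophile adding to a flavan-4-yl cation is expected to enter trans to O3, which gives the C4 epimer, and the 5-deoxy upper unit has no chiral-pool source. The feature exploited is that C3 of ring C is a carbinol flanked by two benzylic methines (C2 and C4) whose aryl groups are both cis to it. That is the pattern produced when hydride adds anti to both aryl groups of a 2,4-diaryl-3-ketone whose two α-hydrogens are acidic enough to equilibrate.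

## Logic of the disconnections

17 to 16: the seven benzyl C–O bonds are cut. One kind of protecting group on all six phenols and on O3 of ring F allows a single neutral release at the end; O3 of ring C needs no protection. The forward step must cleave seven ethers without opening the benzylic C2–O1 bonds of rings C and F or the C4–C8 bond.

16 to 15 (key disconnection): the C3–H bond of ring C is cut and the configurations at C2 and C4 are given up, so the carbinol becomes a ketone flanked by two epimerisable methines. In one sentence, the route is a dynamic-kinetic asymmetric hydrogenation of 15, a ketone with no fixed configuration in its upper unit. The gain is that three contiguous stereocentres disappear at once and the precursor may be any mixture of C2/C4 isomers. The forward step demands that both α-centres equilibrate faster than the carbonyl is reduced, that hydride arrives anti to both aryl groups, and that the catalyst selects the (2R,4S) series.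

15 to 13: the C2–H bond is cut (hydride removed), which turns ring C into a flat, aromatic benzopyrylium ring. The upper unit then has no stereocentre, and ring C can be assembled by flavonoid chemistry. The forward hydride transfer must dearomatise the pyrylium ring but stop at the ketone oxidation level.

13 to 4 + 10: the C4–C8 bond between rings C and D is cut as an aryl anion at C8 and a carbonyl carbon at C4. The 8 versus 6 regiochemistry is fixed by the position of the halogen in 4, and the bond is made to an sp2 carbon, so no stereochemical question arises. Ring A has no 5-substituent, which leaves the carbonyl of 10 open. The forward step needs 1,2-addition rather than conjugate addition, followed by acid-driven aromatisation.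

4 to 3 to 2 to 1: the C8–Br bond and then the five O–benzyl bonds are cut, leading to the commercial chiral-pool flavan 1, which brings both stereocentres of ring F. The bromination must choose C8 over C6; the benzylations must not epimerise C2.

10 to 9 to 7 to 5 + 6: the O–Si bond is cut, then the O1–C2 and C3–O bonds of ring C (oxidative cyclisation of a chalcone), then the C2–C3 bond (aldol condensation). This reduces the upper unit to two commercial benzyl-protected aromatics. The only demand is that the oxidative cyclisation follows the six-membered (flavonol) pathway.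

## Other disconnections considered

Alternative 1: the first route that comes to mind. The C4–C8 bond is cut heterolytically into a flavan-4-yl cation and a nucleophilic arene. The forward key step is Friedel–Crafts coupling of the C4-activated, enantiopure 2,3-cis electrophile A1 with 3 under TiCl4 or BF3·OEt2. It is rejected on three grounds.
- The cation from A1 is expected to be attacked on the face opposite O3 and the ring B aryl group, which would place the new bond trans to O3, the C4 epimer of what is needed.
- A 5-deoxy cation is less stabilised, so stronger acid would be needed, which lowers C8/C6 selectivity and invites oligomerisation.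
- A1 itself requires an enantioselective synthesis of a 2,3-cis 5-deoxyflavan-3-ol followed by C4 oxidation, many more steps than the flat upper unit used here.

Alternative 2: the same bond with reversed polarity on a stereodefined ketone. Aryllithium 11 is added to the enantiopure 2,3-cis flavan-4-one A2, and the tertiary carbinol A3 is then deoxygenated ionically (Bu3SnH or Et3SiH with CF3CO2H), the hydride entering anti to O3. The sense at C4 would be correct, but C2 and C3 must already be in place. A2 is the less stable 2,3-cis isomer, and its C3–H is α to the carbonyl, so it can epimerise to trans under the basic addition conditions. A2 also needs a long enantioselective synthesis. The chosen plan keeps the secure aryllithium-to-carbonyl bond formation but uses a flat flavonol and sets C2, C3 and C4 together.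

Alternative 3: ring C is cut at O1–C2 and C3–C4. The forward key step is a hetero-Diels–Alder reaction between the ortho-quinone methide A5, generated by acid from carbinol A4 (11 plus 4-(benzyloxy)-2-hydroxybenzaldehyde), and the (Z)-enol acetate A6; the endo mode would close ring C all-cis. The idea builds the ring and three centres in one step, but three selectivities are unsecured.
- Regiochemistry depends on the aryl group outweighing the acyloxy group as donor in A6.
- The methide carbon of A5 carries the strongly donating ring D, which favours a stepwise cationic path; that would lose the Z geometry and allow acyloxy participation at C2 (2,3-trans).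
- The absolute sense would rest on a chiral acid distinguishing the faces of A5, whose stereogenic unit is remote, while the same acid threatens the C4–C8 bond.

The hydrogenation chosen addresses the same three centres with a reaction class already used for contiguous triads on six-membered ketones.

Key step: step 9

Assumption: the sense of induction of the ruthenium catalyst on ketone 15 cannot be derived with certainty from the model for simple 2-arylcyclohexanones, so the (S)-Xyl-SDP/(R,R)-DPEN complex is written; if it is the mismatched antipode, its mirror image is used with no other change (Xyl-SDP = 7,7'-bis[di(3,5-dimethylphenyl)phosphino]-1,1'-spirobiindane, DPEN = 1,2-diphenylethane-1,2-diamine).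

In the names below, "penta-O-benzylepicatechin-8-yl" stands for (2R,3R)-3,5,7-tris(benzyloxy)-2-[3,4-bis(benzyloxy)phenyl]chroman-8-yl.

## Route

Step 1
Reactants: 1 (−)-epicatechin
Product: 2 5,7,3',4'-tetra-O-benzyl-(−)-epicatechin
Conditions: BnBr (4.2 equiv), K2CO3, DMF, 0 °C to rt
Reagents that add atoms: benzyl bromide, BrCc1ccccc1
Why: Williamson etherification; carbonate deprotonates only the four phenols, so the secondary 3-OH stays free, and the mild base at room temperature should leave C2 and C3 untouched.

Step 2
Reactants: 2 5,7,3',4'-tetra-O-benzyl-(−)-epicatechin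
Product: 3 3,5,7,3',4'-penta-O-benzyl-(−)-epicatechin
Conditions: NaH, BnBr, Bu4NI (cat.), DMF, 0 °C to rt
Reagents that add atoms: benzyl bromide, BrCc1ccccc1
Why: Williamson etherification of the secondary alkoxide; with every phenol capped, the quinone-methide pathway for C2 epimerisation is closed.

Step 3
Reactants: 3 3,5,7,3',4'-penta-O-benzyl-(−)-epicatechin
Product: 4 8-bromo-3,5,7,3',4'-penta-O-benzyl-(−)-epicatechin
Conditions: NBS (1.0 equiv), CH2Cl2, −78 °C to 0 °C
Reagents that add atoms: N-bromosuccinimide, O=C1CCC(=O)N1Br
Why: Electrophilic aromatic bromination of the phloroglucinol-type ring D; C8, flanked by the ring oxygen and not by two benzyloxy groups, is the more accessible of the two free positions, the usual preference of 5,7-di-O-alkylated flavan-3-ols.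

Step 4
Reactants: 5 1-[4-(benzyloxy)-2-hydroxyphenyl]ethan-1-one; 6 4-(benzyloxy)benzaldehyde
Product: 7 (E)-1-[4-(benzyloxy)-2-hydroxyphenyl]-3-[4-(benzyloxy)phenyl]prop-2-en-1-one
Conditions: KOH (aq.), EtOH, rt; then dilute HCl
Reagents that add atoms: none
Why: Claisen–Schmidt condensation; aldol addition of the methyl ketone enolate to the non-enolisable aldehyde and E1cB dehydration should give the conjugated E-alkene.

Step 5
Reactants: 7 (E)-1-[4-(benzyloxy)-2-hydroxyphenyl]-3-[4-(benzyloxy)phenyl]prop-2-en-1-one
Product: 9 7-(benzyloxy)-2-[4-(benzyloxy)phenyl]-3-hydroxy-4H-chromen-4-one, via racemic trans-dihydroflavonol 8 (not isolated)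
Conditions: 30% H2O2, NaOH (aq.), MeOH/THF, 0 °C to rt; then dilute HCl
Reagents that add atoms: hydrogen peroxide, OO
Why: Algar–Flynn–Oyamada reaction; hydroperoxide-mediated oxidative cyclisation gives 8, whose enolate is oxidised on to the aromatic chromone, and a chalcone without a 6'-substituent is expected to follow the flavonol and not the aurone pathway.

Step 6
Reactants: 9 7-(benzyloxy)-2-[4-(benzyloxy)phenyl]-3-hydroxy-4H-chromen-4-one
Product: 10 7-(benzyloxy)-2-[4-(benzyloxy)phenyl]-3-[(tert-butyldimethylsilyl)oxy]-4H-chromen-4-one
Conditions: TBSCl, imidazole, DMF, rt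
Reagents that add atoms: tert-butyldimethylsilyl chloride, CC(C)(C)[Si](C)(C)Cl
Why: Silylation of the enolic 3-OH removes the only acidic proton so that the C4 carbonyl can accept an organolithium; the silyl ether is chosen because it should hydrolyse readily once ring C becomes a pyrylium cation.

Step 7
Reactants: 4 8-bromo-3,5,7,3',4'-penta-O-benzyl-(−)-epicatechin; 10 7-(benzyloxy)-2-[4-(benzyloxy)phenyl]-3-[(tert-butyldimethylsilyl)oxy]-4H-chromen-4-one
Product: 13 7-(benzyloxy)-2-[4-(benzyloxy)phenyl]-3-hydroxy-4-(penta-O-benzylepicatechin-8-yl)chromenylium chloride, via aryllithium 11 (not isolated), via lithium alkoxide 12 (not isolated)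
Conditions: 4, n-BuLi, THF, −78 °C; add 10, −78 to 0 °C; then 2 M HCl (aq.)/THF, rt
Reagents that add atoms: hydrogen chloride, Cl (chloride counter-ion of 13); n-butyllithium, [Li]CCCC (lithium of 11 and 12 only)
Why: Bromine–lithium exchange gives 11, which adds 1,2 to the chromone carbonyl, the classical entry to 4-substituted flavylium salts; acid then ionises the tertiary, doubly benzylic alkoxide 12 to the aromatic benzopyrylium and hydrolyses the now labile silyl ether. The absent 5-substituent on ring A keeps C4 accessible, and no stereocentre is created.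

Step 8
Reactants: 13 7-(benzyloxy)-2-[4-(benzyloxy)phenyl]-3-hydroxy-4-(penta-O-benzylepicatechin-8-yl)chromenylium chloride
Product: 15 7-(benzyloxy)-2-[4-(benzyloxy)phenyl]-4-(penta-O-benzylepicatechin-8-yl)chroman-3-one (mixture of C2/C4 stereoisomers), via enol 14 (not isolated)
Conditions: Hantzsch ester (diethyl 2,6-dimethyl-1,4-dihydropyridine-3,5-dicarboxylate, 1.2 equiv), CH2Cl2, rt, Ar; then filtration through silica
Reagents that add atoms: none
Why: Hydride transfer from a 1,4-dihydropyridine to a benzopyrylium cation dearomatises ring C; attack at C2, the less hindered electrophilic carbon, gives enol 14, which tautomerises to the ketone (delivery at C4 would end in the same ketone). The organic hydride donor cannot reduce the ketone or touch benzyl ethers, and the undefined configuration at C2 and C4 is intended.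

Step 9
Reactants: 15 7-(benzyloxy)-2-[4-(benzyloxy)phenyl]-4-(penta-O-benzylepicatechin-8-yl)chroman-3-one (mixture of C2/C4 stereoisomers)
Product: 16 (2R,3R,4S)-7-(benzyloxy)-2-[4-(benzyloxy)phenyl]-4-(penta-O-benzylepicatechin-8-yl)chroman-3-ol
Conditions: RuCl2[(S)-Xyl-SDP][(R,R)-DPEN] (1 mol%), KOtBu (20 mol%), H2 (50 atm), i-PrOH/toluene, 25 °C
Reagents that add atoms: none
Why: Noyori-type bifunctional hydrogenation with dynamic kinetic resolution, the reaction type established for racemic 2-aryl- and 2,6-disubstituted cyclohexanones, here applied to a 2,4-diarylchroman-3-one. KOtBu equilibrates both α-centres of 15 through the C2 and C4 enolates (C2–H is benzylic and α to O1, C4–H is doubly benzylic), so all four C2/C4 isomers feed one reacting isomer under Curtin–Hammett conditions. The ruthenium dihydride with its diamine N–H transfers hydride and proton to C3=O in an outer-sphere six-membered transition state; no ring is closed. C3 is controlled by the substrate: hydride should arrive on the carbonyl face that carries only the pseudo-axial H2 and H4, anti to both aryl groups, the sense in which bulky hydride donors reduce flavan-3-ones and 2-arylcyclohexanones, leaving O3 axial and cis to both aryls. C2 and C4 are controlled by selection: the 2,4-cis ketone with both aryl groups pseudo-equatorial should be reduced much faster than the trans isomers, in which one aryl is axial and shields the reacting face. The chiral pocket of the catalyst then chooses between the (2R,4S) and (2S,4R) cis-ketones, which differ strongly at the two flanks (unhindered ring B aryl and O1 at C2, di-ortho-substituted ring D and ring A at C4). The selectivities needed are therefore cis over trans and carbonyl face (both from the substrate) and the absolute series (from the catalyst, helped or opposed by the remote 2R,3R unit, which makes the two outcomes separable diastereomers). Benzyl ethers and arenes are inert to this homogeneous catalyst.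

Step 10
Reactants: 16 (2R,3R,4S)-7-(benzyloxy)-2-[4-(benzyloxy)phenyl]-4-(penta-O-benzylepicatechin-8-yl)chroman-3-ol
Product: 17 (2R,3R,4S)-2-(4-hydroxyphenyl)-4-[(2R,3R)-2-(3,4-dihydroxyphenyl)-3,5,7-trihydroxychroman-8-yl]chromane-3,7-diol (target, CNP0118995.5)
Conditions: H2 (1 atm), Pd(OH)2/C, THF/MeOH/H2O, rt
Reagents that add atoms: none
Why: Hydrogenolysis of the seven benzyl ethers under neutral conditions, the standard end game for benzylated proanthocyanidins; the benzylic C2–O1 bonds of rings C and F and the C4–C8 bond are expected to survive, and no stereocentre is affected.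

## Compound list

1 | (−)-epicatechin, (2R,3R)-2-(3,4-dihydroxyphenyl)chromane-3,5,7-triol | c1c(O)cc(O)c2c1O[C@H](c3ccc(O)c(O)c3)[C@H](O)C2 | starting material
2 | 5,7,3',4'-tetra-O-benzyl-(−)-epicatechin | c5c(OCc7ccccc7)cc(OCc7ccccc7)c4c5O[C@H](c6ccc(OCc7ccccc7)c(OCc7ccccc7)c6)[C@H](O)C4 | intermediate
3 | 3,5,7,3',4'-penta-O-benzyl-(−)-epicatechin | c5c(OCc7ccccc7)cc(OCc7ccccc7)c4c5O[C@H](c6ccc(OCc7ccccc7)c(OCc7ccccc7)c6)[C@H](OCc7ccccc7)C4 | intermediate
4 | 8-bromo-3,5,7,3',4'-penta-O-benzyl-(−)-epicatechin | Brc5c(OCc7ccccc7)cc(OCc7ccccc7)c4c5O[C@H](c6ccc(OCc7ccccc7)c(OCc7ccccc7)c6)[C@H](OCc7ccccc7)C4 | intermediate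
5 | 1-[4-(benzyloxy)-2-hydroxyphenyl]ethan-1-one | CC(=O)c1ccc(OCc2ccccc2)cc1O | starting material
6 | 4-(benzyloxy)benzaldehyde | O=Cc1ccc(OCc2ccccc2)cc1 | starting material
7 | (E)-1-[4-(benzyloxy)-2-hydroxyphenyl]-3-[4-(benzyloxy)phenyl]prop-2-en-1-one | O=C(/C=C/c1ccc(OCc2ccccc2)cc1)c1ccc(OCc2ccccc2)cc1O | intermediate
8 | racemic trans-7-(benzyloxy)-2-[4-(benzyloxy)phenyl]-3-hydroxychroman-4-one (2R,3R enantiomer drawn) | c7ccccc7COc1ccc([C@H]2Oc3cc(OCc7ccccc7)ccc3C(=O)[C@@H]2O)cc1 | intermediate (not isolated)
9 | 7-(benzyloxy)-2-[4-(benzyloxy)phenyl]-3-hydroxy-4H-chromen-4-one | O=c1c(O)c(-c2ccc(OCc3ccccc3)cc2)oc2cc(OCc3ccccc3)ccc12 | intermediate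
10 | 7-(benzyloxy)-2-[4-(benzyloxy)phenyl]-3-[(tert-butyldimethylsilyl)oxy]-4H-chromen-4-one | O=c1c(O[Si](C)(C)C(C)(C)C)c(-c2ccc(OCc3ccccc3)cc2)oc2cc(OCc3ccccc3)ccc12 | intermediate
11 | 8-lithio-3,5,7,3',4'-penta-O-benzyl-(−)-epicatechin | [Li]c5c(OCc7ccccc7)cc(OCc7ccccc7)c4c5O[C@H](c6ccc(OCc7ccccc7)c(OCc7ccccc7)c6)[C@H](OCc7ccccc7)C4 | intermediate (not isolated)
12 | lithium 7-(benzyloxy)-2-[4-(benzyloxy)phenyl]-3-[(tert-butyldimethylsilyl)oxy]-4-(penta-O-benzylepicatechin-8-yl)-4H-chromen-4-olate (C4 epimers) | [Li+].[O-]C1(c5c(OCc7ccccc7)cc(OCc7ccccc7)c4c5O[C@H](c6ccc(OCc7ccccc7)c(OCc7ccccc7)c6)[C@H](OCc7ccccc7)C4)C(O[Si](C)(C)C(C)(C)C)=C(c2ccc(OCc7ccccc7)cc2)Oc3cc(OCc7ccccc7)ccc13 | intermediate (not isolated)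
13 | 7-(benzyloxy)-2-[4-(benzyloxy)phenyl]-3-hydroxy-4-(penta-O-benzylepicatechin-8-yl)chromenylium chloride | [Cl-].Oc1c(-c2ccc(OCc7ccccc7)cc2)[o+]c3cc(OCc7ccccc7)ccc3c1-c5c(OCc7ccccc7)cc(OCc7ccccc7)c4c5O[C@H](c6ccc(OCc7ccccc7)c(OCc7ccccc7)c6)[C@H](OCc7ccccc7)C4 | intermediate
14 | 7-(benzyloxy)-2-[4-(benzyloxy)phenyl]-4-(penta-O-benzylepicatechin-8-yl)-2H-chromen-3-ol (C2 epimers) | OC1=C(c5c(OCc7ccccc7)cc(OCc7ccccc7)c4c5O[C@H](c6ccc(OCc7ccccc7)c(OCc7ccccc7)c6)[C@H](OCc7ccccc7)C4)c3ccc(OCc7ccccc7)cc3OC1c2ccc(OCc7ccccc7)cc2 | intermediate (not isolated)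
15 | 7-(benzyloxy)-2-[4-(benzyloxy)phenyl]-4-(penta-O-benzylepicatechin-8-yl)chroman-3-one (mixture of C2/C4 stereoisomers) | O=C1C(c5c(OCc7ccccc7)cc(OCc7ccccc7)c4c5O[C@H](c6ccc(OCc7ccccc7)c(OCc7ccccc7)c6)[C@H](OCc7ccccc7)C4)c3ccc(OCc7ccccc7)cc3OC1c2ccc(OCc7ccccc7)cc2 | intermediate
16 | (2R,3R,4S)-7-(benzyloxy)-2-[4-(benzyloxy)phenyl]-4-(penta-O-benzylepicatechin-8-yl)chroman-3-ol | c7ccccc7COc1ccc([C@H]2Oc3cc(OCc7ccccc7)ccc3[C@@H](c5c(OCc7ccccc7)cc(OCc7ccccc7)c4c5O[C@H](c6ccc(OCc7ccccc7)c(OCc7ccccc7)c6)[C@H](OCc7ccccc7)C4)[C@H]2O)cc1 | intermediate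
17 | (2R,3R,4S)-2-(4-hydroxyphenyl)-4-[(2R,3R)-2-(3,4-dihydroxyphenyl)-3,5,7-trihydroxychroman-8-yl]chromane-3,7-diol | Oc1ccc([C@H]2Oc3cc(O)ccc3[C@@H](c3c(O)cc(O)c4c3O[C@H](c3ccc(O)c(O)c3)[C@H](O)C4)[C@H]2O)cc1 | target

## Step count and least certain steps

Total step count: 10. Longest linear sequence: 7 steps (steps 1, 2, 3, 7, 8, 9, 10 from 1; equally steps 4, 5, 6, 7, 8, 9, 10 from 5 and 6).

Step 9 (key step). Most likely to go wrong:
- slow or failed hydrogenation, because both flanks of the carbonyl are arylated and ring D is very bulky;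
- epimerisation at C2 slower than reduction, so that the resolution is not dynamic;
- a mismatched pairing of catalyst and lower unit, giving poor selection of the absolute series;
- oxidation of the enolate by adventitious oxygen.

Fallback, setting out from 15 and returning at 16: 15 is equilibrated with DBU to the 2,4-cis pair and reduced at −78 °C with LiBH(s-Bu)3, a stoichiometric substrate-controlled reduction that delivers hydride anti to both aryl groups without epimerisation. This should give 16 together with the all-cis (2S,3S,4R) upper-unit diastereomer F1. The two are diastereomers because of the lower unit and are separated by chromatography. F1 is oxidised with Dess–Martin periodinane back to 15 and recycled.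

Step 7. Most likely to go wrong:
- failure of the 1,2-addition of the hindered, di-ortho-substituted aryllithium (quenching by benzylic C–H, attack at silicon, conjugate addition at C2);
- migration of the silyl group from O3 to the new alkoxide, which should still converge on 13 in acid but may slow the ionisation.

Fallback, setting out from 10 and 3 and returning at 15: the carbonyl of 10 is reduced with LiAlH4 and the crude allylic alcohol is ionised and desilylated with aqueous HCl to the C4-unsubstituted 7-(benzyloxy)-2-[4-(benzyloxy)phenyl]-3-hydroxychromenylium chloride F2. The arene 3, without bromine, is then added to C4 of F2 in acetonitrile at room temperature, a Friedel–Crafts-type dearomatising addition of the kind known for flavylium ions and phloroglucinol-type nucleophiles. Tautomerisation of the resulting enol gives 15 directly. The price is that regiocontrol now rests on the inherent C8 over C6 preference of 3, so a 6-linked isomer may have to be removed.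

Step 8. Most likely to go wrong:
- deprotonation of 13 to a 3-oxidopyrylium betaine that dimerises or accepts hydride sluggishly;
- slow hydride transfer at two hindered positions;
- re-oxidation of the electron-rich enol or ketone to the pyrylium by air.

Fallback, setting out from 4 and 10 and returning at 15: the addition of step 7 is repeated but quenched with aqueous NH4Cl, so that the neutral tertiary carbinol 7-(benzyloxy)-2-[4-(benzyloxy)phenyl]-3-[(tert-butyldimethylsilyl)oxy]-4-(penta-O-benzylepicatechin-8-yl)-4H-chromen-4-ol F3 is kept. Bu4NF buffered with AcOH unmasks the α-hydroxy ketone 7-(benzyloxy)-2-[4-(benzyloxy)phenyl]-4-hydroxy-4-(penta-O-benzylepicatechin-8-yl)chroman-3-one F4. SmI2 in THF/MeOH then cleaves the tertiary α-C–O bond through the ketyl and enolate to give 15 without passing through a pyrylium ion.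

Step 10. Most likely to go wrong:
- incomplete cleavage of seven ethers on a crowded molecule;
- partial hydrogenolysis of a benzylic C2–O1 bond;
- oxidative loss of the free catechol-containing product during isolation.

Fallback, setting out from 16 and returning at 17: the crude hydrogenolysis mixture is not isolated as the free phenol but acetylated in the same flask (Ac2O, pyridine) to the octa-O-acetate of 17 F5. F5 is stable, is purified on silica, and can be freed of partly benzylated material, which is resubmitted. 17 is then released by methanolysis with NaOMe in degassed MeOH at 0 °C and neutralised with an acidic resin.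

## Further compounds

F1 | step 9 | (2S,3S,4R)-7-(benzyloxy)-2-[4-(benzyloxy)phenyl]-4-(penta-O-benzylepicatechin-8-yl)chroman-3-ol | c7ccccc7COc1ccc([C@@H]2Oc3cc(OCc7ccccc7)ccc3[C@H](c5c(OCc7ccccc7)cc(OCc7ccccc7)c4c5O[C@H](c6ccc(OCc7ccccc7)c(OCc7ccccc7)c6)[C@H](OCc7ccccc7)C4)[C@@H]2O)cc1
F2 | step 7 | 7-(benzyloxy)-2-[4-(benzyloxy)phenyl]-3-hydroxychromenylium chloride | [Cl-].Oc1cc2ccc(OCc3ccccc3)cc2[o+]c1-c1ccc(OCc2ccccc2)cc1
F3 | step 8 | 7-(benzyloxy)-2-[4-(benzyloxy)phenyl]-3-[(tert-butyldimethylsilyl)oxy]-4-(penta-O-benzylepicatechin-8-yl)-4H-chromen-4-ol (C4 epimers) | OC1(c5c(OCc7ccccc7)cc(OCc7ccccc7)c4c5O[C@H](c6ccc(OCc7ccccc7)c(OCc7ccccc7)c6)[C@H](OCc7ccccc7)C4)C(O[Si](C)(C)C(C)(C)C)=C(c2ccc(OCc7ccccc7)cc2)Oc3cc(OCc7ccccc7)ccc13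
F4 | step 8 | 7-(benzyloxy)-2-[4-(benzyloxy)phenyl]-4-hydroxy-4-(penta-O-benzylepicatechin-8-yl)chroman-3-one (stereoisomers at C2 and C4) | OC1(c5c(OCc7ccccc7)cc(OCc7ccccc7)c4c5O[C@H](c6ccc(OCc7ccccc7)c(OCc7ccccc7)c6)[C@H](OCc7ccccc7)C4)C(=O)C(c2ccc(OCc7ccccc7)cc2)Oc3cc(OCc7ccccc7)ccc13
F5 | step 10 | octa-O-acetate of 17 | CC(=O)Oc1ccc([C@H]2Oc3cc(OC(C)=O)ccc3[C@@H](c5c(OC(C)=O)cc(OC(C)=O)c4c5O[C@H](c6ccc(OC(C)=O)c(OC(C)=O)c6)[C@H](OC(C)=O)C4)[C@H]2OC(C)=O)cc1
A1 | alternative 1 | (2R,3R,4S)-3,7-bis(benzyloxy)-2-[4-(benzyloxy)phenyl]-4-(2-ethoxyethoxy)chromane (2,3-cis-3,4-trans C4 electrophile) | c7ccccc7COc1ccc([C@H]2Oc3cc(OCc7ccccc7)ccc3[C@H](OCCOCC)[C@H]2OCc7ccccc7)cc1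
A2 | alternative 2 | (2R,3S)-7-(benzyloxy)-2-[4-(benzyloxy)phenyl]-3-[(tert-butyldimethylsilyl)oxy]chroman-4-one (2,3-cis) | c7ccccc7COc1ccc([C@H]2Oc3cc(OCc7ccccc7)ccc3C(=O)[C@H]2O[Si](C)(C)C(C)(C)C)cc1
A3 | alternative 2 | 2,3-cis-7-(benzyloxy)-2-[4-(benzyloxy)phenyl]-3-[(tert-butyldimethylsilyl)oxy]-4-(penta-O-benzylepicatechin-8-yl)chroman-4-ol (C4 not defined) | c7ccccc7COc1ccc([C@H]2Oc3cc(OCc7ccccc7)ccc3C(O)(c5c(OCc7ccccc7)cc(OCc7ccccc7)c4c5O[C@H](c6ccc(OCc7ccccc7)c(OCc7ccccc7)c6)[C@H](OCc7ccccc7)C4)[C@H]2O[Si](C)(C)C(C)(C)C)cc1
A4 | alternative 3 | [4-(benzyloxy)-2-hydroxyphenyl](penta-O-benzylepicatechin-8-yl)methanol (carbinol epimers) | OC(c1ccc(OCc7ccccc7)cc1O)c5c(OCc7ccccc7)cc(OCc7ccccc7)c4c5O[C@H](c6ccc(OCc7ccccc7)c(OCc7ccccc7)c6)[C@H](OCc7ccccc7)C4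
A5 | alternative 3 | 3-(benzyloxy)-6-[(penta-O-benzylepicatechin-8-yl)methylidene]cyclohexa-2,4-dien-1-one (ortho-quinone methide, alkene geometry not defined) | O=C1C=C(OCc7ccccc7)C=CC1=Cc5c(OCc7ccccc7)cc(OCc7ccccc7)c4c5O[C@H](c6ccc(OCc7ccccc7)c(OCc7ccccc7)c6)[C@H](OCc7ccccc7)C4
A6 | alternative 3 | (Z)-2-[4-(benzyloxy)phenyl]ethenyl acetate | CC(=O)O/C=C\c1ccc(OCc2ccccc2)cc1
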